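(The rate constants are made up; the result is computed.)

- The charge cannot carry the whole of the starting material through to tetra adduct: that takes 40.0 mM of coupling partner, more than the 10.0 mM charged, so coupling partner is the limiting reagent in each set-up.

| flask | starting material | coupling partner | time | remark |
|---|---|---|---|---|
| north-east | 10 mM (fed, over 30.0 h) | 10.0 mM | 30 h | a stirred flask in which starting material is dosed at a steady rate over 30.0 h without added volume, worked up at 30 h |
| south-west | 10 mM | 10.0 mM (fed, over 30.0 h) | 30 h | all but coupling partner at the start; coupling partner goes in evenly over 30.0 h, the run ends at 30 h |
| north | 10 mM | 10.0 mM |  | a single well-mixed tank run continuously and read at steady state, 30 h in it on average |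
| south-east | 10 mM | 10.0 mM | 30 h | everything together in a closed stirred flask, run for 30 h |

- the set-up with the highest share of tris adduct in all that became tris adduct or tetra adduct, at the outlet or at the end ("none" if the first two lie within 2 percentage points) (north-east / south-west / north / south-east / none)
- share of tris adduct in all that became tris adduct or tetra adduct, at the outlet or at the end, north-east
- share of tris adduct in all that became tris adduct or tetra adduct, at the outlet or at the end, south-west
- share of tris adduct in all that became tris adduct or tetra adduct, at the outlet or at the end, north
- share of tris adduct in all that became tris adduct or tetra adduct, at the outlet or at the end, south-east

- amounts and yields of released group count idle adduct too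
- the stated concentrations are those of everything mixed, before any reaction; amounts are the same in each set-up
- the feed brings no volume worth counting
- run time (north-east): 30 h

    coupling partner + first product → bis adduct + released group (k1 = 25 L mol⁻¹ h⁻¹)
    coupling partner + released group ⇌ idle adduct, settled at all times (K2 = 130 L mol⁻¹)
    coupling partner + tris adduct → tetra adduct + released group (k3 = 33 L mol⁻¹ h⁻¹)
    coupling partner + bis adduct → tris adduct + released group (k4 = 7.9 L mol⁻¹ h⁻¹)
    starting material + coupling partner → first product + released group (k5 = 23 L mol⁻¹ h⁻¹)

- Our reckoning covers the tank, north. At steady state, tetra adduct leaves by the outlet as fast as the tris-to-tetra step makes it, so [tetra adduct]/[tris adduct] equals that step's constant times free [coupling partner] times the mean time in the tank. We call this ratio the burn number, and the share of tris adduct is one over one plus the burn number. What we lack is free [coupling partner].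
- First instants: in the closed flask, south-east, with partner as charged, tris adduct has a half-life of 2.1 h by the tris-to-tetra step alone, short against 30 h and shorter than the 8.8 h of bis adduct by its own step. Free partner is about to matter.
- Middle: each step frees released group, and the balance constant times partner as charged is 1.3 in south-east, above 1, so idle adduct must be counted.
- First round, tank, north: we guess 7.50 mM of partner used, counting the released group as free. The 2.50 mM left then divides into free partner of 1.27 mM and idle adduct.
- Second round, tank, north: we put that free partner into the tank balances, each species fed by the one before it and lost to the outlet and the next step. They return 7.75 mM of partner used. Taking the idle adduct out of the released group, free partner becomes 1.20 mM.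
- End, tank, north: the burn number is 1.19, so we commit to a share of 45.7%.
- The forecast named south-west best, with 43% for north-east, 77% for south-west, 45% for north and 70% for south-east, holding that “Slow partner feed keeps that exposure lowest”.
- The simulation gives 45.1% for north-east, 75.5% for south-west, 44.7% for north and 69.2% for south-east, so south-west is best.

- Free partner in the tank, north, stands at 1.25 mM, against our 1.20 mM. Put in place of our 1.19, that value gives a burn number of 1.24 and a share of 44.7%. In the fed flask, south-west, partner peaks at 1.33 mM, where the same product over 30 h is 1.32, and tetra adduct per tris adduct ends at 0.325, about a quarter of it.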